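**Retrosynthetic overview**

1. Feature: in the carbocycle C5–C10, quaternary C10 (methyl C14, vinyl C1=C2) adjoins the C9 methylene, which is bonded to oxygen-bearing C8. C10 is therefore treated as a methyl-divinyl carbon, one vinyl of which is spent to make C9.
2. Late stage: the C8 ester comes from the 8α-alcohol and the cyclic acetonide (dioxepine) form of the side-chain acid; the C11 methylene comes from a Mannich/elimination sequence; the 8α-hydroxyl comes from the C8 ketone.
3. Key disconnection: the C8=C9 bond, by ring-closing metathesis between one of two diastereotopic C10 vinyl groups and a C8 silyl enol ether on a preformed trans lactone. This closes the carbocycle and makes C10 stereogenic.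
4. The lactone (O, C6, C7, C11, C12) comes from a syn-aldol of a succinate imide with the C5 aldehyde, followed by lactonisation; the imide carbonyl becomes C8.
5. The C5–C10 bond and the C5 configuration come from an enantioselective Ireland–Claisen rearrangement. Ring order: γ-lactone first (step 7), cyclohexene second (step 11).

Key step: step 11

Assumption: the sense of induction of the (S,S)-bromodiazaborolidine in step 3 is assigned by analogy with its propionate cases; if a first run shows the mirror-image sense, the other antipode of that reagent is used and nothing else changes. The matched antipode of the molybdenum complex in step 11 cannot be predicted.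

**Route**

Step 1
Reactants: 1 (2Z)-3-methylpent-2-en-4-yn-1-ol
Product: 2 (2Z)-3-methylpenta-2,4-dien-1-ol
Conditions: H2 (1 atm), Pd/CaCO3 poisoned with Pb(OAc)2 (Lindlar catalyst), quinoline, EtOAc–hexane, 0 °C, stopped after 1 equiv H2
Reagents that add atoms: none
Why: Lindlar semihydrogenation takes the terminal alkyne to the vinyl group and stops there, and the trisubstituted alkene is not touched.

Step 2
Reactants: 2 (2Z)-3-methylpenta-2,4-dien-1-ol; 3 3-methylbut-3-enoic acid
Product: 4 (2Z)-3-methylpenta-2,4-dien-1-yl 3-methylbut-3-enoate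
Conditions: DCC, DMAP (5 mol %), CH2Cl2, 0 °C
Reagents that add atoms: none
Why: Steglich esterification, run cold with little DMAP so that the β,γ-unsaturated acid is not isomerised into conjugation.

Step 3
Reactants: 4 (2Z)-3-methylpenta-2,4-dien-1-yl 3-methylbut-3-enoate
Product: 6 (2R)-3-ethenyl-3-methyl-2-(prop-1-en-2-yl)pent-4-enoic acid, via boron ketene acetal 5 (not isolated)
Conditions: (S,S)-2-bromo-1,3-bis[3,5-bis(trifluoromethyl)phenylsulfonyl]-4,5-diphenyl-1,3,2-diazaborolidine (1.2 equiv), Et3N, toluene–hexane, −78 °C, then −20 → 4 °C; aqueous work-up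
Reagents that add atoms: none
Why: Enantioselective boron-mediated Ireland–Claisen rearrangement: the [3,3] shift of ketene acetal 5 bonds the ester α-carbon (C5) to the methyl-bearing alkene carbon (C10), which ends with two identical vinyl groups, so C5 is the only stereocentre and its R configuration is set by the face selection of the chiral diazaborolidine.

Step 4
Reactants: 6 (2R)-3-ethenyl-3-methyl-2-(prop-1-en-2-yl)pent-4-enoic acid
Product: 7 (2R)-3-ethenyl-3-methyl-2-(prop-1-en-2-yl)pent-4-en-1-ol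
Conditions: LiAlH4, Et2O, 0 °C
Reagents that add atoms: none
Why: Hydride reduction of the acid to the primary alcohol, which leaves the isolated alkenes alone and cannot epimerise C5.

Step 5
Reactants: 7 (2R)-3-ethenyl-3-methyl-2-(prop-1-en-2-yl)pent-4-en-1-ol
Product: 8 (2R)-3-ethenyl-3-methyl-2-(prop-1-en-2-yl)pent-4-enal
Conditions: Dess–Martin periodinane, NaHCO3, CH2Cl2, 0 °C; used at once without chromatography
Reagents that add atoms: none
Why: Dess–Martin oxidation is non-basic, so the α-isopropenyl aldehyde should form without epimerisation at C5 or migration of the double bond into conjugation.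

Step 6
Reactants: 9 (4R)-4-benzyl-1,3-oxazolidin-2-one; 10 methyl 4-chloro-4-oxobutanoate
Product: 11 methyl 4-[(4R)-4-benzyl-2-oxo-1,3-oxazolidin-3-yl]-4-oxobutanoate
Conditions: Et3N, DMAP (cat.), CH2Cl2, 0 °C → rt
Reagents that add atoms: none
Why: N-acylation of the oxazolidinone by the acid chloride under DMAP catalysis.

Step 7
Reactants: 11 methyl 4-[(4R)-4-benzyl-2-oxo-1,3-oxazolidin-3-yl]-4-oxobutanoate; 8 (2R)-3-ethenyl-3-methyl-2-(prop-1-en-2-yl)pent-4-enal
Product: 14 (4R)-4-benzyl-3-{[(2S,3R)-2-[(3R)-4-ethenyl-2,4-dimethylhexa-1,5-dien-3-yl]-5-oxooxolan-3-yl]carbonyl}-1,3-oxazolidin-2-one, via dibutylboron Z-enolate 12 (not isolated), via syn-aldol adduct 13 (not isolated)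
Conditions: 11 (1.3 equiv), Bu2BOTf, iPr2NEt, CH2Cl2, 0 °C; 8, −78 → 0 °C; pH 7 buffer, MeOH, H2O2, 0 °C; then PPTS (cat.), toluene, 50 °C
Reagents that add atoms: none
Why: Evans syn-aldol through the Zimmerman–Traxler chair of the Z-boron enolate, in which the (R)-benzyl auxiliary fixes C7 and C6 as the syn pair under reagent control, followed by acid-catalysed γ-lactonisation of the C6 hydroxyl onto the methyl ester, which turns the syn adduct into the trans-4,5-disubstituted lactone.

Step 8
Reactants: 14 (4R)-4-benzyl-3-{[(2S,3R)-2-[(3R)-4-ethenyl-2,4-dimethylhexa-1,5-dien-3-yl]-5-oxooxolan-3-yl]carbonyl}-1,3-oxazolidin-2-one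
Product: 15 (2S,3R)-2-[(3R)-4-ethenyl-2,4-dimethylhexa-1,5-dien-3-yl]-5-oxooxolane-3-carboxylic acid
Conditions: LiOH, H2O2, THF–H2O, 0 °C; Na2SO3; HCl to pH 2
Reagents that add atoms: hydrogen peroxide (acting as LiOOH), OO
Why: Hydroperoxide hydrolysis cleaves the exocyclic imide carbonyl selectively, and acidification recloses any lactone that was opened.

Step 9
Reactants: 15 (2S,3R)-2-[(3R)-4-ethenyl-2,4-dimethylhexa-1,5-dien-3-yl]-5-oxooxolane-3-carboxylic acid
Product: 17 (4R,5S)-4-acetyl-5-[(3R)-4-ethenyl-2,4-dimethylhexa-1,5-dien-3-yl]oxolan-2-one, via acid chloride 16 (not isolated)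
Conditions: 1-chloro-N,N,2-trimethylprop-1-en-1-amine, CH2Cl2, 0 °C → rt; then Me2CuLi, THF, −78 °C
Reagents that add atoms: lithium dimethylcuprate, [Li+].C[Cu-]C
Why: Neutral acid chloride formation (no HCl to add to the isopropenyl group) and Gilman cuprate ketone synthesis, which stops at the methyl ketone and leaves the lactone alone at −78 °C.

Step 10
Reactants: 17 (4R,5S)-4-acetyl-5-[(3R)-4-ethenyl-2,4-dimethylhexa-1,5-dien-3-yl]oxolan-2-one
Product: 18 (4R,5S)-4-{1-[(tert-butyldimethylsilyl)oxy]ethenyl}-5-[(3R)-4-ethenyl-2,4-dimethylhexa-1,5-dien-3-yl]oxolan-2-one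
Conditions: TBSOTf (1.1 equiv), Et3N, CH2Cl2, −78 → −20 °C
Reagents that add atoms: tert-butyldimethylsilyl triflate, CC(C)(C)[Si](C)(C)OS(=O)(=O)C(F)(F)F
Why: Soft enolisation and O-silylation of the ketone at its unhindered methyl group, since the other α-position (C7) is a hindered methine and the lactone is not enolised at this temperature.

Step 11
Reactants: 18 (4R,5S)-4-{1-[(tert-butyldimethylsilyl)oxy]ethenyl}-5-[(3R)-4-ethenyl-2,4-dimethylhexa-1,5-dien-3-yl]oxolan-2-one
Product: 19 (3aR,6R,7R,7aS)-4-[(tert-butyldimethylsilyl)oxy]-6-ethenyl-6-methyl-7-(prop-1-en-2-yl)-3a,6,7,7a-tetrahydro-1-benzofuran-2(3H)-one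
Conditions: Mo(N-2,6-iPr2C6H3)(CHCMe2Ph)[3,3'-di-tert-butyl-5,5',6,6'-tetramethyl-1,1'-biphenyl-2,2'-diolate] (10 mol %, enantiomer chosen for the C10 configuration of 19), C6H6 (0.01 M), 22 → 50 °C, ethylene swept out with argon; the two antipodes of the complex are run in parallel and the matched one kept
Reagents that add atoms: none
Why: Proposed new method: the molybdenum alkylidene exchanges with one of the two C10 vinyl groups, the new Mo=CH–C10 alkylidene adds to the 1,1-disubstituted C8 silyl enol ether to give a molybdacyclobutane, and cycloreversion releases the cyclic enol ether with the C8=C9 bond and Mo=CH2, so ethylene is lost overall; the closest known reactions are molybdenum-catalysed ring-closing metathesis of olefinic enol ethers and catalytic asymmetric ring-closing metathesis of trienes that creates all-carbon quaternary stereocentres. The carbocycle C5–C10 closes as a six-membered ring by joining C9 to C8 across the trans-disubstituted lactone, and this is the only unstrained mode, because vinyl–vinyl closure would give a cyclopropene, vinyl–isopropenyl closure a cyclobutene, and enol ether–isopropenyl closure a tetrasubstituted cyclopentene trans-fused to the lactone. C10 becomes stereogenic in this step, and its configuration (methyl axial and cis to the C5 isopropenyl group, spectator vinyl equatorial) is to be set by the chiral biphenolate acting on a chair-like closure in which the C5 isopropenyl group is equatorial. The selectivity needed is the choice between the two diastereotopic vinyl groups; the substrate contributes only the fixed equatorial C5 substituent next to C10, since an axial methyl and an axial vinyl cost about the same, so the two alkylidenes must interconvert by degenerate exchange and the ligand must decide at ring closure, which is why both antipodes of the complex and related chiral diolates would be screened. The substrate carries no protic group, and the lactone, the silyl enol ether and the isopropenyl group are tolerated by this class of alkylidene; the temperature is kept at or below 50 °C so that the acyclic 1,5-diene does not undergo Cope rearrangement.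

Step 12
Reactants: 19 (3aR,6R,7R,7aS)-4-[(tert-butyldimethylsilyl)oxy]-6-ethenyl-6-methyl-7-(prop-1-en-2-yl)-3a,6,7,7a-tetrahydro-1-benzofuran-2(3H)-one
Product: 20 (3aR,6R,7R,7aS)-6-ethenyl-6-methyl-7-(prop-1-en-2-yl)hexahydro-1-benzofuran-2,4-dione
Conditions: 1 M HCl, THF, 0 °C
Reagents that add atoms: none
Why: Acid hydrolysis of the silyl enol ether gives the C8 ketone with C9 as a methylene, and C7 stays in the more stable trans-fused, all-equatorial arrangement.

Step 13
Reactants: 20 (3aR,6R,7R,7aS)-6-ethenyl-6-methyl-7-(prop-1-en-2-yl)hexahydro-1-benzofuran-2,4-dione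
Product: 21 (3aS,4R,6R,7R,7aS)-6-ethenyl-4-hydroxy-6-methyl-7-(prop-1-en-2-yl)hexahydro-1-benzofuran-2(3H)-one
Conditions: SmI2 (3 equiv), iPrOH, THF, 0 °C → rt
Reagents that add atoms: none
Why: Electron-transfer ketone reduction with SmI2 and a proton donor, in which the ketyl and the derived organosamarium settle before protonation so that the C8 hydroxyl should end equatorial (8α, cis to H7), whereas hydride donors would be steered by the axial C10 methyl toward the axial alcohol; the lactone and the isolated alkenes are not reduced without HMPA.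

Step 14
Reactants: 21 (3aS,4R,6R,7R,7aS)-6-ethenyl-4-hydroxy-6-methyl-7-(prop-1-en-2-yl)hexahydro-1-benzofuran-2(3H)-one
Product: 22 (3aR,4R,6R,7R,7aS)-4-[(tert-butyldimethylsilyl)oxy]-6-ethenyl-6-methyl-7-(prop-1-en-2-yl)hexahydro-1-benzofuran-2(3H)-one
Conditions: TBSOTf, 2,6-lutidine, CH2Cl2, 0 °C
Reagents that add atoms: tert-butyldimethylsilyl triflate, CC(C)(C)[Si](C)(C)OS(=O)(=O)C(F)(F)F
Why: Silyl protection of the secondary alcohol so that the lactone can be enolised in the next step.

Step 15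
Reactants: 22 (3aR,4R,6R,7R,7aS)-4-[(tert-butyldimethylsilyl)oxy]-6-ethenyl-6-methyl-7-(prop-1-en-2-yl)hexahydro-1-benzofuran-2(3H)-one
Product: 24 3-[(dimethylamino)methyl] derivative of 22 (C11 epimers), via lithium enolate 23 (not isolated)
Conditions: LiN(iPr)2, THF, −78 °C; then CH2=NMe2+ I−, −78 → 0 °C
Reagents that add atoms: dimethylmethylideneammonium iodide (Eschenmoser's salt), C=[N+](C)C.[I-]
Why: Mannich reaction of the lactone enolate with Eschenmoser's salt installs C13 on C11; the new C11 centre is removed in the next step, so its configuration does not matter.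

Step 16
Reactants: 24 3-[(dimethylamino)methyl] derivative of 22 (C11 epimers)
Product: 26 (3aR,4R,6R,7R,7aS)-4-[(tert-butyldimethylsilyl)oxy]-6-ethenyl-6-methyl-3-methylidene-7-(prop-1-en-2-yl)hexahydro-1-benzofuran-2(3H)-one, via ammonium iodide 25 (not isolated)
Conditions: MeI, THF, rt; then aq. NaHCO3, EtOAc, rt
Reagents that add atoms: none
Why: Quaternisation of the amine and E1cB elimination of trimethylamine give the α-methylene lactone under mild base.

Step 17
Reactants: 26 (3aR,4R,6R,7R,7aS)-4-[(tert-butyldimethylsilyl)oxy]-6-ethenyl-6-methyl-3-methylidene-7-(prop-1-en-2-yl)hexahydro-1-benzofuran-2(3H)-one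
Product: 27 (3aS,4R,6R,7R,7aS)-6-ethenyl-4-hydroxy-6-methyl-3-methylidene-7-(prop-1-en-2-yl)hexahydro-1-benzofuran-2(3H)-one
Conditions: HF·pyridine, pyridine, THF, 0 °C → rt
Reagents that add atoms: none
Why: Fluoride-mediated desilylation under buffered, weakly nucleophilic conditions that do not add to the α-methylene lactone.

Step 18
Reactants: 28 but-2-yne-1,4-diol
Product: 30 (2E)-2-iodobut-2-ene-1,4-diol, via vinylstannane 29 (not isolated)
Conditions: Bu3SnH, PdCl2(PPh3)2 (2 mol %), THF, rt; then I2, CH2Cl2, 0 °C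
Reagents that add atoms: iodine, II
Why: Palladium-catalysed syn-hydrostannation of the symmetrical alkyne followed by iododestannylation with retention places the two hydroxymethyl groups cis, which is the geometry of the side chain.

Step 19
Reactants: 30 (2E)-2-iodobut-2-ene-1,4-diol
Product: 31 5-iodo-2,2-dimethyl-4,7-dihydro-1,3-dioxepine
Conditions: 2,2-dimethoxypropane, PPTS (cat.), CH2Cl2, rt
Reagents that add atoms: 2,2-dimethoxypropane, COC(C)(C)OC
Why: Transketalisation to the seven-membered acetonide, which can form only because the two hydroxymethyl groups are cis and which then locks that geometry.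

Step 20
Reactants: 31 5-iodo-2,2-dimethyl-4,7-dihydro-1,3-dioxepine
Product: 33 2,2-dimethyl-4,7-dihydro-1,3-dioxepine-5-carboxylic acid, via vinyllithium 32 (not isolated)
Conditions: t-BuLi (2.1 equiv), Et2O, −78 °C; then CO2, −78 → 0 °C; cold dilute HCl to pH 4
Reagents that add atoms: carbon dioxide, O=C=O
Why: Iodine–lithium exchange and carboxylation; the cyclic vinyllithium cannot lose its β-alkoxide without forming a seven-membered cyclic allene, so it should persist at −78 °C.

Step 21
Reactants: 27 (3aS,4R,6R,7R,7aS)-6-ethenyl-4-hydroxy-6-methyl-3-methylidene-7-(prop-1-en-2-yl)hexahydro-1-benzofuran-2(3H)-one; 33 2,2-dimethyl-4,7-dihydro-1,3-dioxepine-5-carboxylic acid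
Product: 34 (3aS,4R,6R,7R,7aS)-6-ethenyl-6-methyl-3-methylidene-2-oxo-7-(prop-1-en-2-yl)octahydro-1-benzofuran-4-yl 2,2-dimethyl-4,7-dihydro-1,3-dioxepine-5-carboxylate
Conditions: DCC, DMAP, CH2Cl2, 0 °C → rt
Reagents that add atoms: none
Why: Steglich esterification of the equatorial C8 hydroxyl; the dioxepine ring holds the alkene geometry of the acid, so acyl activation cannot scramble it.

Step 22
Reactants: 34 (3aS,4R,6R,7R,7aS)-6-ethenyl-6-methyl-3-methylidene-2-oxo-7-(prop-1-en-2-yl)octahydro-1-benzofuran-4-yl 2,2-dimethyl-4,7-dihydro-1,3-dioxepine-5-carboxylate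
Product: 35 CNP0309506.1, (3aS,4R,6R,7R,7aS)-6-ethenyl-6-methyl-3-methylidene-2-oxo-7-(prop-1-en-2-yl)octahydro-1-benzofuran-4-yl (2E)-4-hydroxy-2-(hydroxymethyl)but-2-enoate
Conditions: AcOH–H2O (4:1), rt
Reagents that add atoms: none
Why: Mild acid hydrolysis of the strained seven-membered acetonide frees the two primary alcohols without touching the ester or the α-methylene lactone.

**Compound list**

1 | (2Z)-3-methylpent-2-en-4-yn-1-ol | C#C/C(C)=C\CO | starting material
2 | (2Z)-3-methylpenta-2,4-dien-1-ol | C=C/C(C)=C\CO | intermediate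
3 | 3-methylbut-3-enoic acid | CC(=C)CC(=O)O | starting material
4 | (2Z)-3-methylpenta-2,4-dien-1-yl 3-methylbut-3-enoate | C=C/C(C)=C\COC(=O)CC(C)=C | intermediate
5 | boron ketene acetal of 4 (E-configured enolate, O-bound to the (S,S)-diazaborolidine) | C=C/C(C)=C\CO/C(=C\C(C)=C)OB1N(S(=O)(=O)c2cc(cc(c2)C(F)(F)F)C(F)(F)F)[C@@H](c2ccccc2)[C@H](c2ccccc2)N1S(=O)(=O)c1cc(cc(c1)C(F)(F)F)C(F)(F)F | intermediate
6 | (2R)-3-ethenyl-3-methyl-2-(prop-1-en-2-yl)pent-4-enoic acid | C=CC(C)(C=C)[C@@H](C(C)=C)C(=O)O | intermediate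
7 | (2R)-3-ethenyl-3-methyl-2-(prop-1-en-2-yl)pent-4-en-1-ol | C=CC(C)(C=C)[C@@H](C(C)=C)CO | intermediate
8 | (2R)-3-ethenyl-3-methyl-2-(prop-1-en-2-yl)pent-4-enal | C=CC(C)(C=C)[C@@H](C(C)=C)C=O | intermediate
9 | (4R)-4-benzyl-1,3-oxazolidin-2-one | O=C1OC[C@@H](Cc2ccccc2)N1 | starting material
10 | methyl 4-chloro-4-oxobutanoate | COC(=O)CCC(=O)Cl | starting material
11 | methyl 4-[(4R)-4-benzyl-2-oxo-1,3-oxazolidin-3-yl]-4-oxobutanoate | COC(=O)CCC(=O)N1C(=O)OC[C@H]1Cc1ccccc1 | intermediate
12 | dibutylboron (Z)-enolate of 11 | CCCCB(CCCC)O/C(=C\CC(=O)OC)N1C(=O)OC[C@H]1Cc1ccccc1 | intermediate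
13 | methyl (3R,4S,5R)-3-{[(4R)-4-benzyl-2-oxo-1,3-oxazolidin-3-yl]carbonyl}-6-ethenyl-4-hydroxy-6-methyl-5-(prop-1-en-2-yl)oct-7-enoate (syn-aldol adduct) | C=CC(C)(C=C)[C@@H](C(C)=C)[C@H](O)[C@@H](CC(=O)OC)C(=O)N1C(=O)OC[C@H]1Cc1ccccc1 | intermediate
14 | (4R)-4-benzyl-3-{[(2S,3R)-2-[(3R)-4-ethenyl-2,4-dimethylhexa-1,5-dien-3-yl]-5-oxooxolan-3-yl]carbonyl}-1,3-oxazolidin-2-one (trans lactone) | C=CC(C)(C=C)[C@@H](C(C)=C)[C@@H]1OC(=O)C[C@H]1C(=O)N1C(=O)OC[C@H]1Cc1ccccc1 | intermediate
15 | (2S,3R)-2-[(3R)-4-ethenyl-2,4-dimethylhexa-1,5-dien-3-yl]-5-oxooxolane-3-carboxylic acid | C=CC(C)(C=C)[C@@H](C(C)=C)[C@@H]1OC(=O)C[C@H]1C(=O)O | intermediate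
16 | (2S,3R)-2-[(3R)-4-ethenyl-2,4-dimethylhexa-1,5-dien-3-yl]-5-oxooxolane-3-carbonyl chloride | C=CC(C)(C=C)[C@@H](C(C)=C)[C@@H]1OC(=O)C[C@H]1C(=O)Cl | intermediate
17 | (4R,5S)-4-acetyl-5-[(3R)-4-ethenyl-2,4-dimethylhexa-1,5-dien-3-yl]oxolan-2-one | C=CC(C)(C=C)[C@@H](C(C)=C)[C@@H]1OC(=O)C[C@H]1C(C)=O | intermediate
18 | (4R,5S)-4-{1-[(tert-butyldimethylsilyl)oxy]ethenyl}-5-[(3R)-4-ethenyl-2,4-dimethylhexa-1,5-dien-3-yl]oxolan-2-one (metathesis precursor) | C=CC(C)(C=C)[C@@H](C(C)=C)[C@@H]1OC(=O)C[C@H]1C(O[Si](C)(C)C(C)(C)C)=C | intermediate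
19 | (3aR,6R,7R,7aS)-4-[(tert-butyldimethylsilyl)oxy]-6-ethenyl-6-methyl-7-(prop-1-en-2-yl)-3a,6,7,7a-tetrahydro-1-benzofuran-2(3H)-one (metathesis product) | C=C[C@@]1(C)C=C(O[Si](C)(C)C(C)(C)C)[C@@H]2CC(=O)O[C@H]2[C@@H]1C(=C)C | intermediate
20 | (3aR,6R,7R,7aS)-6-ethenyl-6-methyl-7-(prop-1-en-2-yl)hexahydro-1-benzofuran-2,4-dione | C=C[C@@]1(C)CC(=O)[C@@H]2CC(=O)O[C@H]2[C@@H]1C(=C)C | intermediate
21 | (3aS,4R,6R,7R,7aS)-6-ethenyl-4-hydroxy-6-methyl-7-(prop-1-en-2-yl)hexahydro-1-benzofuran-2(3H)-one (equatorial 8α-alcohol) | C=C[C@@]1(C)C[C@@H](O)[C@@H]2CC(=O)O[C@H]2[C@@H]1C(=C)C | intermediate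
22 | (3aR,4R,6R,7R,7aS)-4-[(tert-butyldimethylsilyl)oxy]-6-ethenyl-6-methyl-7-(prop-1-en-2-yl)hexahydro-1-benzofuran-2(3H)-one | C=C[C@@]1(C)C[C@@H](O[Si](C)(C)C(C)(C)C)[C@@H]2CC(=O)O[C@H]2[C@@H]1C(=C)C | intermediate
23 | lithium enolate of lactone 22 | C=C[C@@]1(C)C[C@@H](O[Si](C)(C)C(C)(C)C)[C@@H]2C=C(O[Li])O[C@H]2[C@@H]1C(=C)C | intermediate
24 | 3-[(dimethylamino)methyl] derivative of 22 (C11 epimers, configuration not controlled) | C=C[C@@]1(C)C[C@@H](O[Si](C)(C)C(C)(C)C)[C@@H]2C(CN(C)C)C(=O)O[C@H]2[C@@H]1C(=C)C | intermediate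
25 | trimethylammonium iodide of 24 (C11 epimers) | C=C[C@@]1(C)C[C@@H](O[Si](C)(C)C(C)(C)C)[C@@H]2C(C[N+](C)(C)C)C(=O)O[C@H]2[C@@H]1C(=C)C.[I-] | intermediate
26 | (3aR,4R,6R,7R,7aS)-4-[(tert-butyldimethylsilyl)oxy]-6-ethenyl-6-methyl-3-methylidene-7-(prop-1-en-2-yl)hexahydro-1-benzofuran-2(3H)-one | C=C[C@@]1(C)C[C@@H](O[Si](C)(C)C(C)(C)C)[C@@H]2C(=C)C(=O)O[C@H]2[C@@H]1C(=C)C | intermediate
27 | (3aS,4R,6R,7R,7aS)-6-ethenyl-4-hydroxy-6-methyl-3-methylidene-7-(prop-1-en-2-yl)hexahydro-1-benzofuran-2(3H)-one | C=C[C@@]1(C)C[C@@H](O)[C@@H]2C(=C)C(=O)O[C@H]2[C@@H]1C(=C)C | intermediate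
28 | but-2-yne-1,4-diol | OCC#CCO | starting material
29 | (2E)-2-(tributylstannyl)but-2-ene-1,4-diol | OC/C=C(\CO)[Sn](CCCC)(CCCC)CCCC | intermediate
30 | (2E)-2-iodobut-2-ene-1,4-diol (hydroxymethyl groups cis) | OC/C=C(\CO)I | intermediate
31 | 5-iodo-2,2-dimethyl-4,7-dihydro-1,3-dioxepine | CC1(C)OCC=C(I)CO1 | intermediate
32 | (2,2-dimethyl-4,7-dihydro-1,3-dioxepin-5-yl)lithium | [Li]C1=CCOC(C)(C)OC1 | intermediate
33 | 2,2-dimethyl-4,7-dihydro-1,3-dioxepine-5-carboxylic acid | CC1(C)OCC=C(CO1)C(=O)O | intermediate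
34 | (3aS,4R,6R,7R,7aS)-6-ethenyl-6-methyl-3-methylidene-2-oxo-7-(prop-1-en-2-yl)octahydro-1-benzofuran-4-yl 2,2-dimethyl-4,7-dihydro-1,3-dioxepine-5-carboxylate | C=C[C@@]1(C)C[C@@H](OC(=O)C3=CCOC(C)(C)OC3)[C@@H]2C(=C)C(=O)O[C@H]2[C@@H]1C(=C)C | intermediate
35 | CNP0309506.1, (3aS,4R,6R,7R,7aS)-6-ethenyl-6-methyl-3-methylidene-2-oxo-7-(prop-1-en-2-yl)octahydro-1-benzofuran-4-yl (2E)-4-hydroxy-2-(hydroxymethyl)but-2-enoate | C=C[C@@]1(C)C[C@@H](OC(=O)/C(=C/CO)CO)[C@@H]2C(=C)C(=O)O[C@H]2[C@@H]1C(=C)C | target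

**Step count**

Total: 22 steps. Longest linear sequence: 18 steps (steps 1–5, 7–17, 21 and 22).

**Steps most likely to fail, with fallbacks**

Step 11 (the proposed new method). The complex may fail to tell the two C10 vinyl groups apart, or initiation at the neopentyl-type vinyl groups may be slower than decay of the catalyst. The fallback uses known chemistry throughout and moves the choice between the two C10 alkenyl groups from the metathesis into the Claisen step. It sets out from enynol 1 and acid 3 and comes back at ketone 20.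

- The alkyne of 1 is kept and silylated instead of reduced. n-BuLi (2.1 equiv) and TBSCl give the O,C-bis-silyl compound F1 (not isolated), and 1 M HCl in THF removes the O-silyl group to leave the C-silylated enynol F2.
- Esterification with 3 as in step 2 gives the enynyl ester F3.
- Under the conditions of step 3 the E-configured boron ketene acetal F4 rearranges through a chair in which the isopropenyl group and the Z-placed silylethynyl group are both axial. C5 and C10 are then created together in the required relation (diastereoselective Ireland–Claisen rearrangement), giving the (2R,3S)-acid F5.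
- The sequence of steps 4 to 10 is repeated: LiAlH4 gives alcohol F6 and Dess–Martin oxidation gives aldehyde F7; the aldol of step 7 gives the syn adduct F8 and then lactone imide F9; LiOOH gives lactone acid F10; the chloroenamine gives acid chloride F11 and Me2CuLi gives methyl ketone F12; TBSOTf and Et3N give silyl enol ether F13.
- F13 has a single vinyl group on C10 and an inert, bulky silylalkyne. Ring-closing metathesis with the achiral second-generation ruthenium catalyst RuCl2(H2IMes)(=CH-2-iPrOC6H4) can therefore give only the bicyclic enol ether F14, with C10 already fixed.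
- TBAF buffered with AcOH removes both silyl groups to give the ethynyl ketone F15, and semihydrogenation over Pd/CaCO3 poisoned with Pb(OAc)2 turns the ethynyl group into the C1=C2 vinyl group of 20.

Step 7. Addition of the bulky boron enolate to the neopentyl-type aldehyde may be slower than α-epimerisation of the aldehyde, or the auxiliary may work against the aldehyde's own facial bias. The fallback relies on substrate control and a small nucleophile; it sets out from aldehyde 8 and comes back at acid 15.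

- The lithium enolate of dimethyl succinate (LiN(iPr)2, THF, −78 °C) adds under Felkin–Anh control, with the quaternary carbon anti and attack past the hydrogen. This sets C6 as required and gives mainly the anti hydroxy diester F16.
- PPTS in toluene closes F16 to the cis lactone methyl ester F17.
- C7 is α to the ester, so DBU in CH2Cl2 at rt equilibrates it to the more stable trans lactone methyl ester F18.
- LiOH in THF–water followed by acidification gives 15.

Step 13. Protonation may occur from the wrong side and give the axial alcohol, or the reduction may be slow enough for the β-acyloxy ketone to eliminate. The fallback accepts the kinetic alcohol and inverts it; it sets out from ketone 20 and comes back at alcohol 21.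

- LiBH(s-Bu)3 in THF at −78 °C attacks from the equatorial side, away from the axial C10 methyl, and gives the axial 8β-alcohol F19.
- Mitsunobu reaction with 4-nitrobenzoic acid, PPh3 and DIAD in toluene inverts C8 to the equatorial 8α 4-nitrobenzoate F20.
- K2CO3 in MeOH, followed by dilute HCl to reclose the lactone, gives 21.

**Further compounds**

F1 | step 11 | tert-butyl{[(2Z)-5-(tert-butyldimethylsilyl)-3-methylpent-2-en-4-yn-1-yl]oxy}dimethylsilane | CC(C)(C)[Si](C)(C)C#C/C(C)=C\CO[Si](C)(C)C(C)(C)C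
F2 | step 11 | (2Z)-5-(tert-butyldimethylsilyl)-3-methylpent-2-en-4-yn-1-ol | CC(C)(C)[Si](C)(C)C#C/C(C)=C\CO
F3 | step 11 | (2Z)-5-(tert-butyldimethylsilyl)-3-methylpent-2-en-4-yn-1-yl 3-methylbut-3-enoate | CC(C)(C)[Si](C)(C)C#C/C(C)=C\COC(=O)CC(C)=C
F4 | step 11 | boron ketene acetal of F3 (E-configured, (S,S)-diazaborolidine) | CC(C)(C)[Si](C)(C)C#C/C(C)=C\CO/C(=C\C(C)=C)OB1N(S(=O)(=O)c2cc(cc(c2)C(F)(F)F)C(F)(F)F)[C@@H](c2ccccc2)[C@H](c2ccccc2)N1S(=O)(=O)c1cc(cc(c1)C(F)(F)F)C(F)(F)F
F5 | step 11 | (2R,3S)-3-[(tert-butyldimethylsilyl)ethynyl]-3-methyl-2-(prop-1-en-2-yl)pent-4-enoic acid | CC(C)(C)[Si](C)(C)C#C[C@@](C)(C=C)[C@@H](C(C)=C)C(=O)O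
F6 | step 11 | (2R,3S)-3-[(tert-butyldimethylsilyl)ethynyl]-3-methyl-2-(prop-1-en-2-yl)pent-4-en-1-ol | CC(C)(C)[Si](C)(C)C#C[C@@](C)(C=C)[C@@H](C(C)=C)CO
F7 | step 11 | (2R,3S)-3-[(tert-butyldimethylsilyl)ethynyl]-3-methyl-2-(prop-1-en-2-yl)pent-4-enal | CC(C)(C)[Si](C)(C)C#C[C@@](C)(C=C)[C@@H](C(C)=C)C=O
F8 | step 11 | syn-aldol adduct of F7 with imide 11 | CC(C)(C)[Si](C)(C)C#C[C@@](C)(C=C)[C@@H](C(C)=C)[C@H](O)[C@@H](CC(=O)OC)C(=O)N1C(=O)OC[C@H]1Cc1ccccc1
F9 | step 11 | trans lactone imide, silylethynyl analogue of 14 | CC(C)(C)[Si](C)(C)C#C[C@@](C)(C=C)[C@@H](C(C)=C)[C@@H]1OC(=O)C[C@H]1C(=O)N1C(=O)OC[C@H]1Cc1ccccc1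
F10 | step 11 | lactone acid, silylethynyl analogue of 15 | CC(C)(C)[Si](C)(C)C#C[C@@](C)(C=C)[C@@H](C(C)=C)[C@@H]1OC(=O)C[C@H]1C(=O)O
F11 | step 11 | acid chloride, silylethynyl analogue of 16 | CC(C)(C)[Si](C)(C)C#C[C@@](C)(C=C)[C@@H](C(C)=C)[C@@H]1OC(=O)C[C@H]1C(=O)Cl
F12 | step 11 | methyl ketone, silylethynyl analogue of 17 | CC(C)(C)[Si](C)(C)C#C[C@@](C)(C=C)[C@@H](C(C)=C)[C@@H]1OC(=O)C[C@H]1C(C)=O
F13 | step 11 | silyl enol ether, silylethynyl analogue of 18 | CC(C)(C)[Si](C)(C)C#C[C@@](C)(C=C)[C@@H](C(C)=C)[C@@H]1OC(=O)C[C@H]1C(O[Si](C)(C)C(C)(C)C)=C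
F14 | step 11 | bicyclic silyl enol ether with a silylethynyl group on C10, analogue of 19 | CC(C)(C)[Si](C)(C)C#C[C@@]1(C)C=C(O[Si](C)(C)C(C)(C)C)[C@@H]2CC(=O)O[C@H]2[C@@H]1C(=C)C
F15 | step 11 | ethynyl ketone, C10-ethynyl analogue of 20 | C#C[C@@]1(C)CC(=O)[C@@H]2CC(=O)O[C@H]2[C@@H]1C(=C)C
F16 | step 7 | dimethyl 2-[(1S,2R)-3-ethenyl-1-hydroxy-3-methyl-2-(prop-1-en-2-yl)pent-4-en-1-yl]butanedioate (anti adduct) | C=CC(C)(C=C)[C@@H](C(C)=C)[C@H](O)[C@H](CC(=O)OC)C(=O)OC
F17 | step 7 | cis lactone methyl ester (C7 epimer of the methyl ester of 15) | C=CC(C)(C=C)[C@@H](C(C)=C)[C@@H]1OC(=O)C[C@@H]1C(=O)OC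
F18 | step 7 | trans lactone methyl ester (methyl ester of 15) | C=CC(C)(C=C)[C@@H](C(C)=C)[C@@H]1OC(=O)C[C@H]1C(=O)OC
F19 | step 13 | axial 8β-alcohol (C8 epimer of 21) | C=C[C@@]1(C)C[C@H](O)[C@@H]2CC(=O)O[C@H]2[C@@H]1C(=C)C
F20 | step 13 | equatorial 8α 4-nitrobenzoate of 21 | C=C[C@@]1(C)C[C@@H](OC(=O)c3ccc(cc3)[N+](=O)[O-])[C@@H]2CC(=O)O[C@H]2[C@@H]1C(=C)C
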